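One ratio carries us from these two runs to the maple run: a run's mean rate over its early rate.

| flask | Sbt | Ptn | time |
|---|---|---|---|
| alder | 0.500 M | 0.550 M |  |
| elm | 0.500 M | 0.280 M |  |
| maple | 1.50 M | 1.70 M | 5.5 min |

| alder run: time / min | alder run: [Pdt] / M | elm run: time / min | elm run: [Pdt] / M |
|---|---|---|---|
| 0.22 | 0.0074 | 0.22 | 0.0060 |
| 0.42 | 0.0216 | 0.42 | 0.0171 |
| 0.80 | 0.0395 | 0.80 | 0.0234 |
| 1.5 | 0.0791 | 1.5 | 0.0507 |
| 2.9 | 0.1560 | 2.9 | 0.0985 |
| 5.5 | 0.2704 | 5.5 | 0.1671 |

(scatter of a reading: 0.002 M)

- the power of [Ptn] that the first rate follows, about the charge of the alder run; measure it at two percent of Sbt made into Pdt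
- Pdt in the maple run at 5.5 min, as a share of the Sbt charged

- Overall: Sbt + Ptn -> Pdt.
- Constant volume, constant temperature.
- Readings of a species count what is bound in complexes too.
- An order is taken over about fifteen percent of the charge, up and down.

We read the table by its rows. Up to 1.5 min, our early rate, the alder run makes Pdt at 0.105 min⁻¹ of its Sbt charge and the elm run at 0.0676 min⁻¹. Both runs charge 0.500 M of Sbt, so we put this difference on Ptn, and its power, taken across the two charges, reads 0.659.

The last row gives 54.1% of the charge in the alder run and 33.4% in the elm run. Replacing each curve by its mean, we get the hold, the mean rate up to 5.5 min over the early rate: 0.932 in the alder run and 0.899 in the elm run.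

What error does that replacement make? The alder hold put on the elm run gives 34.7% against the 33.4% read.

No run varies Sbt, so we assume the first power. We then reckon the early rate of the maple run at 0.222 min⁻¹ of its charge. With the alder hold, that gives 114% by 5.5 min, which is more than the charge. Sbt is the limiting reagent there. With the elm hold it gives 110%, which is more than the charge too. A hold of 0.820 already reaches the full charge, so we commit to a maple share close to it.

The forecast gave 0.6 for the order and 30% for the maple run, from 20% to 50%, adding that “the uncertainty is skewed high”.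

The order comes to 0.57, and the maple run gives 94.0%.

    Sbt + Ptn → Pdt (0.9060 L mol⁻¹ min⁻¹)
    Sbt + Ptn → Ofp (0.1110 L mol⁻¹ min⁻¹)
    Sbt + Ptn + Pdt → 2 Pdt (5.544 L² mol⁻² min⁻¹)
    2 Ptn ⇌ Ptn2, settled at all times (18.80 L mol⁻¹)

One step has Pdt joining Sbt and Ptn, with constant 5.54 L² mol⁻² min⁻¹. Against our reckoned early rate, the maple result is a hold of 0.771, beside 0.932 in the alder run and 0.899 in the elm run.

All runs are simulated on assumed constants, and the scatter is random.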